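Attenol A is cut at C10–C11, next to the spiro carbon. The oxolane ring (O, C14, C13, C12, spiro C11) is read as four contiguous carbons plus one oxygen lying between the stereogenic CH (C14) and the acyl-level carbon C11, that is, as a 2-alkylcyclobutanone awaiting oxygen insertion. Commercial cyclobutanone supplies all four ring carbons. Its SAMP azaenolate opens an (S)-epoxide, fixing C14 and C16. A Baeyer–Villiger ring expansion (four- to five-membered) then delivers the γ-lactone with retention at C14 and an untouched alkene. A C1–C10 alkyllithium adds to the lactone carbonyl, and acid desilylation closes the oxane ring under anomeric control.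

Key step: step 5

Remark on numbering: attenol numbering is used throughout. C1 is the CH2OH carbon, C11 the spiro carbon and C21 the terminal =CH2. The target is (6R,7R,8R,11S,14S,16S,3Z).
Remark on the chemistry: γ-hydroxy ketones are ring–chain tautomers. Compound 10 is written in its open form. Compounds 31 and 32 are written as lactols (both anomers at C11).

Step 1
Reactants: 1 (S)-epichlorohydrin; 2 but-3-en-1-ylmagnesium bromide
Product: 4 (2S)-2-(pent-4-en-1-yl)oxirane, via chlorohydrin 3 (not isolated)
Conditions: CuI (10 mol %), THF, −40 → 0 °C; aq. quench; then powdered NaOH, Et2O, rt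
Reagents that add atoms: none
Why: Copper-catalysed Grignard opening of the epoxide at its CH2 terminus, followed by Williamson-type closure of chlorohydrin 3, never touches the C–O stereocentre (future C16), so the (S) configuration is carried into 4.

Step 2
Reactants: 5 cyclobutanone; 6 SAMP, (S)-1-amino-2-(methoxymethyl)pyrrolidine
Product: 7 cyclobutanone SAMP hydrazone
Conditions: neat, 4 Å MS, 60 °C
Reagents that add atoms: none
Why: This is a plain hydrazone condensation of an unhindered, strained ketone with the chiral hydrazine, and no stereocentre is formed.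

Step 3
Reactants: 7 cyclobutanone SAMP hydrazone; 4 (2S)-2-(pent-4-en-1-yl)oxirane
Product: 9 SAMP hydrazone of (2S)-2-[(2S)-2-hydroxyhept-6-en-1-yl]cyclobutanone, via lithium azaenolate 8 (not isolated)
Conditions: LDA, THF, 0 °C; then 4, −78 °C → rt; H2O
Reagents that add atoms: none
Why: In this Enders SAMP-hydrazone alkylation the lithium-chelated azaenolate 8 reacts on the face left open by the methoxymethyl arm and opens 4 by SN2 at its CH2 carbon, which should set C14 as (S) by the usual SAMP topicity while C16 comes unchanged from 4.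

Step 4
Reactants: 9 SAMP hydrazone of (2S)-2-[(2S)-2-hydroxyhept-6-en-1-yl]cyclobutanone
Product: 10 (2S)-2-[(2S)-2-hydroxyhept-6-en-1-yl]cyclobutan-1-one
Conditions: sat. aq. oxalic acid, Et2O, rt
Reagents that add atoms: water, O
Why: Two-phase oxalic acid hydrolysis of SAMP hydrazones spares α-stereocentres and alkenes, and any C14 epimerisation should drift towards the wanted isomer because its ring tautomer carries the pentenyl chain on the convex face of the cis-fused 2-oxabicyclo[3.2.0]heptan-1-ol.

Step 5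
Reactants: 10 (2S)-2-[(2S)-2-hydroxyhept-6-en-1-yl]cyclobutan-1-one
Product: 12 (5S)-5-[(2S)-2-hydroxyhept-6-en-1-yl]oxolan-2-one, via Criegee perhydrate 11 (not isolated)
Conditions: 30% aq. H2O2, AcOH, 0 °C
Reagents that add atoms: hydrogen peroxide, OO
Why: In this Baeyer–Villiger oxidation hydrogen peroxide adds to the strained carbonyl C11 to give perhydrate 11 (Criegee adduct), whose C11–C14 bond, antiperiplanar to the O–O bond, migrates to oxygen as water leaves. The oxolane ring is therefore not closed end to end but grows out of the cyclobutane by a 1,2-carbon-to-oxygen shift that inserts one oxygen between C11 and C14 (four- to five-membered). No stereocentre is created: C14 migrates with retention, as is general for this reaction, and C16 is a spectator. Regioselectivity between C14 (secondary) and C12 (primary) is needed and is secured by the higher migratory aptitude of the more substituted carbon. Chemoselectivity over the terminal alkene is secured by ring strain, which lets the nucleophilic oxidant H2O2/AcOH react at 0 °C, where a monosubstituted alkene should not be epoxidised. The free C16 hydroxyl takes part only in a reversible hemiketal and stays free in 12, because the seven-membered lactone isomer is disfavoured against the γ-lactone.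

Step 6
Reactants: 12 (5S)-5-[(2S)-2-hydroxyhept-6-en-1-yl]oxolan-2-one
Product: 13 (5S)-5-[(2S)-2-(tert-butyldimethylsilyloxy)hept-6-en-1-yl]oxolan-2-one
Conditions: TBSCl, imidazole, DMF, rt
Reagents that add atoms: TBSCl, CC(C)(C)[Si](C)(C)Cl
Why: Standard silyl ether protection of a secondary alcohol removes the only acidic proton before the organolithium step.

Step 7
Reactants: 14 tert-butyl(but-3-yn-1-yloxy)dimethylsilane; 15 methyl (2R)-glycidate
Product: 17 methyl (2R)-7-(tert-butyldimethylsilyloxy)-2-hydroxyhept-4-ynoate, via lithium acetylide 16 (not isolated)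
Conditions: n-BuLi, THF, −78 °C; BF3·OEt2; then 15, −78 °C
Reagents that add atoms: none
Why: In this Yamaguchi–Hirao alkynylation the BF3-activated epoxide is opened by acetylide 16 at the unsubstituted carbon faster than the ester is attacked at −78 °C, so the (R) carbinol centre (C6) comes intact from the chiral pool.

Step 8
Reactants: 17 methyl (2R)-7-(tert-butyldimethylsilyloxy)-2-hydroxyhept-4-ynoate
Product: 18 methyl (2R)-2,7-bis(tert-butyldimethylsilyloxy)hept-4-ynoate
Conditions: TBSCl, imidazole, DMF, rt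
Reagents that add atoms: TBSCl, CC(C)(C)[Si](C)(C)Cl
Why: Standard silyl ether formation on an α-hydroxy ester leaves C6 unaffected.

Step 9
Reactants: 18 methyl (2R)-2,7-bis(tert-butyldimethylsilyloxy)hept-4-ynoate
Product: 19 methyl (2R,4Z)-2,7-bis(tert-butyldimethylsilyloxy)hept-4-enoate
Conditions: H2 (1 atm), Lindlar catalyst, quinoline, EtOAc, rt
Reagents that add atoms: none
Why: Lindlar semihydrogenation delivers hydrogen syn to the alkyne and sets the (Z)-C3=C4 alkene at a stage where no other alkene competes.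

Step 10
Reactants: 19 methyl (2R,4Z)-2,7-bis(tert-butyldimethylsilyloxy)hept-4-enoate
Product: 20 (2R,4Z)-2,7-bis(tert-butyldimethylsilyloxy)hept-4-enal
Conditions: DIBAL-H (1.05 equiv), CH2Cl2, −78 °C; aq. Rochelle salt
Reagents that add atoms: none
Why: In this DIBAL-H partial reduction the aluminium hemiacetal of an α-silyloxy ester persists at −78 °C and releases the aldehyde only on work-up, without touching C6.

Step 11
Reactants: 20 (2R,4Z)-2,7-bis(tert-butyldimethylsilyloxy)hept-4-enal; 21 trans-2-butene
Product: 25 (3R,4R,5R,7Z)-5,10-bis(tert-butyldimethylsilyloxy)-3-methyldeca-1,7-dien-4-ol, via crotylpotassium 22 (not isolated), via crotylborane 23 (not isolated), via borinate 24 (not isolated)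
Conditions: 21, KOt-Bu, n-BuLi, THF, −78 → −45 °C; (+)-Ipc2BOMe [from (−)-α-pinene], −78 °C; BF3·OEt2; 20, −78 °C; then NaOH, 30% H2O2, rt
Reagents that add atoms: none
Why: Brown crotylboration proceeds through a closed chair transition state in which the (E)-crotyl geometry sets the C7/C8 anti relation, and the isopinocampheyl groups derived from (−)-α-pinene direct attack to the aldehyde face that gives (7R,8R), the 6,7-syn pattern, by reagent control.

Step 12
Reactants: 25 (3R,4R,5R,7Z)-5,10-bis(tert-butyldimethylsilyloxy)-3-methyldeca-1,7-dien-4-ol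
Product: 26 (3R,4R,5R,7Z)-5,10-bis(tert-butyldimethylsilyloxy)-3-methyl-4-(triethylsilyloxy)deca-1,7-diene
Conditions: TESOTf, 2,6-lutidine, CH2Cl2, −78 → 0 °C
Reagents that add atoms: TESOTf, CC[Si](CC)(CC)OS(=O)(=O)C(F)(F)F
Why: Silyl triflate silylation copes with the hindered C7 alcohol, and TES is chosen as the most acid-labile group so that O7 can be freed first.

Step 13
Reactants: 26 (3R,4R,5R,7Z)-5,10-bis(tert-butyldimethylsilyloxy)-3-methyl-4-(triethylsilyloxy)deca-1,7-diene
Product: 28 (3R,4R,5R,7Z)-5,10-bis(tert-butyldimethylsilyloxy)-3-methyl-4-(triethylsilyloxy)dec-7-en-1-ol, via alkylborane 27 (not isolated)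
Conditions: 9-BBN (1.2 equiv), THF, 0 °C → rt; then NaOH, 30% H2O2, 0 °C
Reagents that add atoms: hydrogen peroxide, OO
Why: In this hydroboration–oxidation 9-BBN adds anti-Markovnikov to the monosubstituted C9=C10 alkene much faster than to the internal (Z)-alkene.

Step 14
Reactants: 28 (3R,4R,5R,7Z)-5,10-bis(tert-butyldimethylsilyloxy)-3-methyl-4-(triethylsilyloxy)dec-7-en-1-ol
Product: 29 (3R,4R,5R,7Z)-5,10-bis(tert-butyldimethylsilyloxy)-1-iodo-3-methyl-4-(triethylsilyloxy)dec-7-ene
Conditions: I2, PPh3, imidazole, CH2Cl2, 0 °C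
Reagents that add atoms: iodine, II
Why: Appel-type iodination is an SN2 displacement at the primary carbon C10 under buffered conditions that silyl ethers and the (Z)-alkene tolerate.

Step 15
Reactants: 29 (3R,4R,5R,7Z)-5,10-bis(tert-butyldimethylsilyloxy)-1-iodo-3-methyl-4-(triethylsilyloxy)dec-7-ene; 13 (5S)-5-[(2S)-2-(tert-butyldimethylsilyloxy)hept-6-en-1-yl]oxolan-2-one
Product: 31 fully silylated C1–C21 lactol (2-alkyl-2-hydroxyoxolane, both C11 anomers), via alkyllithium 30 (not isolated)
Conditions: t-BuLi (2.1 equiv), Et2O–pentane, −78 °C; then 13, −78 °C; pH 7 buffer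
Reagents that add atoms: none
Why: Lithium–iodine exchange followed by acyl addition of the alkyllithium to the γ-lactone forms C10–C11, the tetrahedral lithium alkoxide holds back a second addition at −78 °C, and the C11 anomeric mixture is inconsequential.

Step 16
Reactants: 31 fully silylated C1–C21 lactol
Product: 33 attenol A, via desilylated lactol 32 (not isolated)
Conditions: 48% aq. HF, MeCN, 0 °C → rt
Reagents that add atoms: none
Why: Acidic global desilylation and spiroketalisation (6-exo-trig attack of O7 on the oxolanyl oxocarbenium ion) run under thermodynamic control, and (11S) should prevail because it places O14 axial on the oxane chair (anomeric effect) while the C7 side chain and the C8 methyl are both equatorial.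

Compound list
1 | (S)-epichlorohydrin | ClC[C@@H]1CO1 | starting material
2 | but-3-en-1-ylmagnesium bromide | C=CCC[Mg]Br | starting material
3 | (2S)-1-chlorohept-6-en-2-ol | C=CCCC[C@H](O)CCl | intermediate
4 | (2S)-2-(pent-4-en-1-yl)oxirane | C=CCCC[C@H]1CO1 | intermediate
5 | cyclobutanone | O=C1CCC1 | starting material
6 | SAMP, (S)-1-amino-2-(methoxymethyl)pyrrolidine | COC[C@@H]1CCCN1N | starting material
7 | cyclobutanone SAMP hydrazone | COC[C@@H]1CCCN1N=C1CCC1 | intermediate
8 | lithium azaenolate of 7 | COC[C@@H]1CCCN1N([Li])C1=CCC1 | intermediate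
9 | SAMP hydrazone of (2S)-2-[(2S)-2-hydroxyhept-6-en-1-yl]cyclobutanone (C=N geometry not specified) | C=CCCC[C@H](O)C[C@@H]1CCC1=NN1CCC[C@H]1COC | intermediate
10 | (2S)-2-[(2S)-2-hydroxyhept-6-en-1-yl]cyclobutan-1-one | C=CCCC[C@H](O)C[C@@H]1CCC1=O | intermediate
11 | Criegee perhydrate of 10 (1-hydroperoxycyclobutan-1-ol, C11 undefined) | C=CCCC[C@H](O)C[C@@H]1CCC1(O)OO | intermediate
12 | (5S)-5-[(2S)-2-hydroxyhept-6-en-1-yl]oxolan-2-one | C=CCCC[C@H](O)C[C@@H]1CCC(=O)O1 | intermediate
13 | (5S)-5-[(2S)-2-(tert-butyldimethylsilyloxy)hept-6-en-1-yl]oxolan-2-one | C=CCCC[C@H](O[Si](C)(C)C(C)(C)C)C[C@@H]1CCC(=O)O1 | intermediate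
14 | tert-butyl(but-3-yn-1-yloxy)dimethylsilane | C#CCCO[Si](C)(C)C(C)(C)C | starting material
15 | methyl (2R)-glycidate | COC(=O)[C@H]1CO1 | starting material
16 | lithium acetylide of 14 | [Li]C#CCCO[Si](C)(C)C(C)(C)C | intermediate
17 | methyl (2R)-7-(tert-butyldimethylsilyloxy)-2-hydroxyhept-4-ynoate | COC(=O)[C@H](O)CC#CCCO[Si](C)(C)C(C)(C)C | intermediate
18 | methyl (2R)-2,7-bis(tert-butyldimethylsilyloxy)hept-4-ynoate | COC(=O)[C@H](O[Si](C)(C)C(C)(C)C)CC#CCCO[Si](C)(C)C(C)(C)C | intermediate
19 | methyl (2R,4Z)-2,7-bis(tert-butyldimethylsilyloxy)hept-4-enoate | COC(=O)[C@H](O[Si](C)(C)C(C)(C)C)C/C=C\CCO[Si](C)(C)C(C)(C)C | intermediate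
20 | (2R,4Z)-2,7-bis(tert-butyldimethylsilyloxy)hept-4-enal | O=C[C@H](O[Si](C)(C)C(C)(C)C)C/C=C\CCO[Si](C)(C)C(C)(C)C | intermediate
21 | trans-2-butene | C/C=C/C | starting material
22 | (E)-crotylpotassium | C/C=C/C[K] | intermediate
23 | (E)-crotylbis(isopinocampheyl)borane, Ipc from (−)-α-pinene | C/C=C/CB([C@H]1C[C@H]2C[C@@H]([C@@H]1C)C2(C)C)[C@H]1C[C@H]2C[C@@H]([C@@H]1C)C2(C)C | intermediate
24 | bis(isopinocampheyl)borinate of 25 | C=C[C@@H](C)[C@@H](OB([C@H]1C[C@H]2C[C@@H]([C@@H]1C)C2(C)C)[C@H]1C[C@H]2C[C@@H]([C@@H]1C)C2(C)C)[C@H](O[Si](C)(C)C(C)(C)C)C/C=C\CCO[Si](C)(C)C(C)(C)C | intermediate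
25 | (3R,4R,5R,7Z)-5,10-bis(tert-butyldimethylsilyloxy)-3-methyldeca-1,7-dien-4-ol | C=C[C@@H](C)[C@@H](O)[C@H](O[Si](C)(C)C(C)(C)C)C/C=C\CCO[Si](C)(C)C(C)(C)C | intermediate
26 | (3R,4R,5R,7Z)-5,10-bis(tert-butyldimethylsilyloxy)-3-methyl-4-(triethylsilyloxy)deca-1,7-diene | C=C[C@@H](C)[C@@H](O[Si](CC)(CC)CC)[C@H](O[Si](C)(C)C(C)(C)C)C/C=C\CCO[Si](C)(C)C(C)(C)C | intermediate
27 | B-alkyl-9-borabicyclo[3.3.1]nonane from 26 (boron on C10) | C1CC2CCCC(C1)B2CC[C@@H](C)[C@@H](O[Si](CC)(CC)CC)[C@H](O[Si](C)(C)C(C)(C)C)C/C=C\CCO[Si](C)(C)C(C)(C)C | intermediate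
28 | (3R,4R,5R,7Z)-5,10-bis(tert-butyldimethylsilyloxy)-3-methyl-4-(triethylsilyloxy)dec-7-en-1-ol | OCC[C@@H](C)[C@@H](O[Si](CC)(CC)CC)[C@H](O[Si](C)(C)C(C)(C)C)C/C=C\CCO[Si](C)(C)C(C)(C)C | intermediate
29 | (3R,4R,5R,7Z)-5,10-bis(tert-butyldimethylsilyloxy)-1-iodo-3-methyl-4-(triethylsilyloxy)dec-7-ene | ICC[C@@H](C)[C@@H](O[Si](CC)(CC)CC)[C@H](O[Si](C)(C)C(C)(C)C)C/C=C\CCO[Si](C)(C)C(C)(C)C | intermediate
30 | alkyllithium from 29 (lithium on C10) | [Li]CC[C@@H](C)[C@@H](O[Si](CC)(CC)CC)[C@H](O[Si](C)(C)C(C)(C)C)C/C=C\CCO[Si](C)(C)C(C)(C)C | intermediate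
31 | fully silylated C1–C21 lactol (O1, O6, O16 TBS; O7 TES; C11 anomers) | C=CCCC[C@H](O[Si](C)(C)C(C)(C)C)C[C@@H]1CCC(O)(CC[C@@H](C)[C@@H](O[Si](CC)(CC)CC)[C@H](O[Si](C)(C)C(C)(C)C)C/C=C\CCO[Si](C)(C)C(C)(C)C)O1 | intermediate
32 | desilylated lactol (C11 anomers) | C=CCCC[C@H](O)C[C@@H]1CCC(O)(CC[C@@H](C)[C@@H](O)[C@H](O)C/C=C\CCO)O1 | intermediate
33 | attenol A | C=CCCC[C@H](O)C[C@@H]1CC[C@@]2(CC[C@@H](C)[C@H]([C@H](O)C/C=C\CCO)O2)O1 | target

Total step count: 16.
Longest linear sequence: 10 steps (steps 7–16). The lactone branch takes 6 steps (steps 1–6) before the union in step 15.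

Steps most likely to fail

Step 3. Opening of the epoxide by azaenolate 8 needs warming well above −78 °C, so facial selectivity at C14 may erode, or the opening may stall.
- The fallback replaces auxiliary control by thermodynamic substrate control. It sets out from 5 and 4 and comes back at 10.
- Compound 5 is condensed with N,N-dimethylhydrazine to cyclobutanone N,N-dimethylhydrazone F1.
- LDA and then 4 give the alkylated dimethylhydrazone F2 as C14 epimers.
- Cu(OAc)2 in THF–H2O hydrolyses it to the C14-epimeric hydroxy ketone F3.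
- Catalytic DBU in THF equilibrates C14 through the enolate while the material rests as its cis-fused hemiketal.
- The exo hemiketal F4 has the pentenyl chain on the convex face and is the ring tautomer of 10, so it should accumulate.
- Residual epimer would be removed by chromatography at the stage of 12.

Step 11. The intrinsic Cornforth/Felkin preference of the α-silyloxy aldehyde for the 6,7-anti adduct opposes the reagent. Facial selectivity may therefore drop, and 20 may epimerise at C6 before it reacts.
- The fallback uses a matched addition followed by inversion. It sets out from 20 and comes back at 25.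
- cis-2-Butene, KOt-Bu/n-BuLi, (−)-Ipc2BOMe and BF3·OEt2 give the (Z)-crotylbis(isopinocampheyl)borane F5.
- Its addition to 20 is matched and should give the 6,7-anti-7,8-syn alcohol F6, which already has the correct C8.
- Mitsunobu inversion at C7 (4-nitrobenzoic acid, PPh3, DIAD, toluene) gives the 4-nitrobenzoate F7.
- K2CO3 in MeOH then releases 25.

Step 16. With all hydroxyls free under acid, ketal exchange may divert material to the isomeric bicyclic ketal that engages O6 and O7. The hindered C6 silyl ether may also demand long acid exposure.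
- The fallback unmasks in stages. It sets out from 31 and comes back at 33.
- PPTS in MeOH–CH2Cl2 at 0 °C removes only the TES group.
- O7 then closes onto C11 while O1, O6 and O16 stay silylated, giving the tris-TBS spiroketal F8.
- TBAF in THF removes the three TBS groups under non-acidic conditions, in which the spiroketal cannot re-equilibrate, and gives 33.

Further compounds
F1 | step 3 | cyclobutanone N,N-dimethylhydrazone | CN(C)N=C1CCC1
F2 | step 3 | N,N-dimethylhydrazone of 2-[(2S)-2-hydroxyhept-6-en-1-yl]cyclobutanone (C14 epimers) | C=CCCC[C@H](O)CC1CCC1=NN(C)C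
F3 | step 3 | 2-[(2S)-2-hydroxyhept-6-en-1-yl]cyclobutan-1-one (C14 epimers) | C=CCCC[C@H](O)CC1CCC1=O
F4 | step 3 | exo-3-(pent-4-en-1-yl)-2-oxabicyclo[3.2.0]heptan-1-ol, ring tautomer of 10 | C=CCCC[C@H]1C[C@@H]2CC[C@]2(O)O1
F5 | step 11 | (Z)-crotylbis(isopinocampheyl)borane, Ipc from (+)-α-pinene | C/C=C\CB([C@@H]1C[C@@H]2C[C@H]([C@H]1C)C2(C)C)[C@@H]1C[C@@H]2C[C@H]([C@H]1C)C2(C)C
F6 | step 11 | (3R,4S,5R,7Z)-5,10-bis(tert-butyldimethylsilyloxy)-3-methyldeca-1,7-dien-4-ol | C=C[C@@H](C)[C@H](O)[C@H](O[Si](C)(C)C(C)(C)C)C/C=C\CCO[Si](C)(C)C(C)(C)C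
F7 | step 11 | 4-nitrobenzoate of 25 | C=C[C@@H](C)[C@@H](OC(=O)c1ccc(cc1)[N+](=O)[O-])[C@H](O[Si](C)(C)C(C)(C)C)C/C=C\CCO[Si](C)(C)C(C)(C)C
F8 | step 16 | 1,6,16-tris-O-TBS attenol A | C=CCCC[C@H](O[Si](C)(C)C(C)(C)C)C[C@@H]1CC[C@@]2(CC[C@@H](C)[C@H]([C@H](O[Si](C)(C)C(C)(C)C)C/C=C\CCO[Si](C)(C)C(C)(C)C)O2)O1
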